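**Retrosynthetic overview**

1. Clerodane numbering is used (C1 = CH–O-isobutyryl; C4=C18 and C8=C17 exocyclic methylenes; C5/C10 ring fusion; C19/C20 methyls on C5/C9; C11–C16 side chain). End game: O6-PMB cleavage, O12 tigloylation, and the hydroxy-lactone from Sharpless epoxidation/epoxy-ester lactonisation of a C12 allylic alcohol made by Nozaki–Hiyama–Kishi coupling of the C12 aldehyde with tert-butyl 3-iodobut-3-enoate.
2. C8=C17 comes from Mannich methylenation of the C7 ketone; C12 from one-carbon Wittig homologation of the C9 formyl group (C11); the O1 isobutyrate is put on after desilylation.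
3. Key disconnection: intramolecular Diels–Alder reaction of an acyclic tetraene aldehyde, forming C5–C10 and C8–C9. Rings A and B form together (ring B as the cycloadduct ring, ring A from the C1–C4 tether); the lactone ring forms last.
4. Enabling feature: ring B holds the C6 carbinol and C7 ketone side by side next to the fusion atom C5, so it is the hydrolysed form of a cyclohexene with a C6=C7 enediol diether. The quaternary C9 carries a one-carbon branch (C11) that can be a formyl group activating a C9=C10 dienophile, and the C1 carbinol next to C10 can steer the facial course.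
5. The precursor comes from acetylacetone (C19, C5–C8), mesityl oxide (C2, C1, C10, C9, C20, C11) and 2,3-dibromopropene (C3, C4, C18), joined by enolate alkylation and a Suzuki–Miyaura coupling (C4–C5).

Key step: step 11

Remark: the target is (1S,5S,6S,9S,10S,12R,13S); "syn/anti to CH3-19" is used below to describe the ring faces.
Remark: in step 19 the enantiomer of the chiral ligand that gives the 12R carbinol is assumed to be fixed on a model aldehyde.

**Route**

Step 1
Reactants: 1 pentane-2,4-dione
Product: 2 3-diazopentane-2,4-dione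
Conditions: 4-acetamidobenzenesulfonyl azide, Et3N, MeCN, 0 °C to rt
Reagents that add atoms: 4-acetamidobenzenesulfonyl azide, CC(=O)Nc1ccc(cc1)S(=O)(=O)N=[N+]=[N-]
Why: Regitz diazo transfer to the doubly activated methylene should proceed cleanly.

Step 2
Reactants: 2 3-diazopentane-2,4-dione; 3 (4-methoxyphenyl)methanol
Product: 4 3-[(4-methoxybenzyl)oxy]pentane-2,4-dione
Conditions: Rh2(OAc)4 (1 mol%), 1,2-dichloroethane, 80 °C
Reagents that add atoms: none
Why: Rhodium-carbenoid O–H insertion into the alcohol is the standard entry to 2-alkoxy-1,3-dicarbonyl compounds and places the future O6 with its PMB group.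

Step 3
Reactants: 4 3-[(4-methoxybenzyl)oxy]pentane-2,4-dione
Product: 5 (Z)-3-[(4-methoxybenzyl)oxy]-4-oxopent-2-en-2-yl trifluoromethanesulfonate (OTf cis to OPMB, CH3 cis to acetyl)
Conditions: aq. Me4NOH, Tf2O, toluene, 0 °C
Reagents that add atoms: trifluoromethanesulfonic anhydride, O=S(=O)(OS(=O)(=O)C(F)(F)F)C(F)(F)F
Why: Cation-controlled enol triflate formation: the non-chelated tetramethylammonium diketonate should be sulfonylated in its extended form, placing OTf anti to the remaining acetyl group, which fixes the later C5=C6 geometry.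

Step 4
Reactants: 5 (Z)-3-[(4-methoxybenzyl)oxy]-4-oxopent-2-en-2-yl trifluoromethanesulfonate
Product: 6 (Z)-4-[(tert-butyldimethylsilyl)oxy]-3-[(4-methoxybenzyl)oxy]penta-2,4-dien-2-yl trifluoromethanesulfonate
Conditions: KN(SiMe3)2, THF, −78 °C; then TBSOTf
Reagents that add atoms: tert-butyldimethylsilyl trifluoromethanesulfonate, CC(C)(C)[Si](C)(C)OS(=O)(=O)C(F)(F)F
Why: Kinetic deprotonation of the methyl ketone and O-silylation should give the cross-conjugated 2-silyloxy diene without touching the triflate alkene.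

Step 5
Reactants: 7 4-methylpent-3-en-2-one (mesityl oxide); 8 2,3-dibromoprop-1-ene
Product: 9 7-bromo-2-methylocta-2,7-dien-4-one
Conditions: LiN(iPr)2, THF, −78 °C; then 8, DMPU, −78 to −20 °C
Reagents that add atoms: none
Why: The kinetic cross-conjugated enolate of the enone should be alkylated at the allylic bromide only (SN2), since the vinylic bromide is inert.

Step 6
Reactants: 9 7-bromo-2-methylocta-2,7-dien-4-one
Product: 10 (S)-7-bromo-2-methylocta-2,7-dien-4-ol
Conditions: (R)-2-methyl-CBS-oxazaborolidine (10 mol%), catecholborane, toluene, −78 °C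
Reagents that add atoms: none
Why: Corey–Bakshi–Shibata reduction with the alkenyl group as the large substituent should give the S carbinol (the future C1) from the R catalyst.

Step 7
Reactants: 10 (S)-7-bromo-2-methylocta-2,7-dien-4-ol
Product: 11 (S)-[(7-bromo-2-methylocta-2,7-dien-4-yl)oxy](tert-butyl)dimethylsilane
Conditions: TBSCl, imidazole, DMF, rt
Reagents that add atoms: tert-butyldimethylsilyl chloride, CC(C)(C)[Si](C)(C)Cl
Why: Silylation keeps the allylic oxygen inert to the oxidation and the palladium steps, where an allylic ester would ionise.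

Step 8
Reactants: 11 (S)-[(7-bromo-2-methylocta-2,7-dien-4-yl)oxy](tert-butyl)dimethylsilane
Product: 13 (S,E)-7-bromo-4-[(tert-butyldimethylsilyl)oxy]-2-methylocta-2,7-dienal, via allylic alcohol 12 (not isolated)
Conditions: SeO2 (cat.), t-BuOOH, salicylic acid (cat.), CH2Cl2, rt; then MnO2, rt
Reagents that add atoms: tert-butyl hydroperoxide, CC(C)(C)OO (oxygen source, relayed by selenium dioxide, O=[Se]=O)
Why: Allylic oxidation with SeO2 (ene reaction/[2,3]-shift) attacks the E-methyl of the trisubstituted alkene and MnO2 takes the allylic alcohol to the enal, so the formyl group ends trans to the chain, as the dienophile needs.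

Step 9
Reactants: 13 (S,E)-7-bromo-4-[(tert-butyldimethylsilyl)oxy]-2-methylocta-2,7-dienal
Product: 14 (S,E)-4-[(tert-butyldimethylsilyl)oxy]-2-methyl-7-(4,4,5,5-tetramethyl-1,3,2-dioxaborolan-2-yl)octa-2,7-dienal
Conditions: bis(pinacolato)diboron, PdCl2(dppf) (3 mol%), KOAc, 1,4-dioxane, 80 °C
Reagents that add atoms: bis(pinacolato)diboron, CC1(C)OB(OC1(C)C)B1OC(C)(C)C(C)(C)O1
Why: Miyaura borylation of the 2-bromoalkene tolerates the enal and the silyl ether.

Step 10
Reactants: 6 (Z)-4-[(tert-butyldimethylsilyl)oxy]-3-[(4-methoxybenzyl)oxy]penta-2,4-dien-2-yl trifluoromethanesulfonate; 14 (S,E)-4-[(tert-butyldimethylsilyl)oxy]-2-methyl-7-(4,4,5,5-tetramethyl-1,3,2-dioxaborolan-2-yl)octa-2,7-dienal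
Product: 15 (2E,4S,8Z)-4,10-bis[(tert-butyldimethylsilyl)oxy]-9-[(4-methoxybenzyl)oxy]-2,8-dimethyl-7-methylideneundeca-2,8,10-trienal
Conditions: Pd(PPh3)4 (5 mol%), K3PO4, H2O (5 equiv), 1,4-dioxane, 45 °C
Reagents that add atoms: none
Why: Suzuki–Miyaura coupling with retention at the triflate carbon joins C4 to C5 and leaves the tether anti and CH3-19 syn to C7 on the new diene.

Step 11
Reactants: 15 (2E,4S,8Z)-4,10-bis[(tert-butyldimethylsilyl)oxy]-9-[(4-methoxybenzyl)oxy]-2,8-dimethyl-7-methylideneundeca-2,8,10-trienal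
Product: 16 Diels–Alder adduct: trans-fused decalin with C4=C18H2, 1-OTBS (1S, equatorial, anti to CH3-19), C5–CH3, enediol diether C6(OPMB)=C7(OTBS), C8H2, C9 bearing CH3-20 (syn to CH3-19) and CHO (C11), H-10 anti to CH3-19
Conditions: toluene (0.01 M), BHT (cat.), 120 °C, sealed tube
Reagents that add atoms: none
Why: Thermal intramolecular Diels–Alder reaction (type 1, four-carbon tether C1–C4): the electron-rich 2-alkoxy-3-silyloxy diene C5=C6–C7=C8 adds to the (E)-2-methyl enal C9=C10, forming C8–C9 and the ring-fusion bond C5–C10, which should lead in an asynchronous transition state because C5 is the β-carbon of the C6 enol ether and C10 the β-carbon of the enal. The closest known reaction type is the intramolecular Diels–Alder reaction of deca-2,7,9-trienals bearing 2-silyloxy dienes, used for trans-decalins with angular methyl groups. Ring B closes as the cyclohexene ring of the [4+2] event and ring A as the six-membered, chair-like tether ring. C9 and C10 follow from the E geometry of the dienophile (suprafacial addition), the face of the dienophile is set by the C1 stereocentre through 1,3-allylic strain with the cis methyl C20 (H-1 eclipses C9=C10, the tether adds anti to OTBS, which becomes equatorial), and C5 follows from the 8Z diene geometry (C19 inside, tether outside) combined with the formyl-endo/tether-exo orientation, giving the trans fusion with C19 and C20 syn. The step needs endo selectivity (trans over cis fusion) and periselectivity over hetero-Diels–Alder addition or [1,5]-hydrogen shift; the endo preference of the formyl group, its smaller size than CH3 beneath the 2,3-dioxygenated diene, and the short tether, which lets only the C5=C6–C7=C8 diene reach the dienophile, should secure both.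

Step 12
Reactants: 16 Diels–Alder adduct (C9–CHO)
Product: 17 methyl enol ether: as 16 with C9–CH=CH–OMe (E/Z mixture)
Conditions: (methoxymethyl)triphenylphosphonium chloride, KN(SiMe3)2, THF, −78 to 0 °C
Reagents that add atoms: (methoxymethyl)triphenylphosphonium chloride, COC[P+](c1ccccc1)(c1ccccc1)c1ccccc1.[Cl-]
Why: Wittig methoxymethylenation of the neopentyl aldehyde adds C12 in masked form; the silyl enol ether is inert to the ylide and the enol ether geometry is irrelevant.

Step 13
Reactants: 17 methyl enol ether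
Product: 18 hydroxy ketone: 1-OH (1S), C7 ketone, 6-OPMB (6S, syn to CH3-19), C8H2, C9–CH=CH–OMe
Conditions: Bu4NF (3 equiv), THF, 0 °C to rt; aq. NH4Cl
Reagents that add atoms: none
Why: Fluoride cleaves the silyl enol ether regiospecifically to the C7 enolate, which should be protonated at C6 from the face anti to the axial methyls C19 and C20 to give the equatorial 6-OPMB, and the same reagent frees O1.

Step 14
Reactants: 18 hydroxy ketone
Product: 19 1-O-isobutyrate of 18
Conditions: isobutyryl chloride, pyridine, DMAP (cat.), CH2Cl2, 0 °C to rt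
Reagents that add atoms: isobutyryl chloride, CC(C)C(Cl)=O
Why: Acylation of the only free hydroxyl installs the C1 ester now that no palladium step follows.

Step 15
Reactants: 19 1-O-isobutyrate
Product: 22 α-methylene ketone (C8=C17H2), via Mannich base 20 (not isolated), via trimethylammonium iodide 21 (not isolated)
Conditions: LiN(iPr)2 (1.2 equiv), THF, −78 °C; CH2=NMe2+ I−, −78 to 0 °C; then MeI, CH2Cl2, rt; then aq. NaHCO3, rt
Reagents that add atoms: N,N-dimethylmethyleneiminium iodide, C=[N+](C)C.[I-]; iodomethane, CI (its methyl is carried only by 21)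
Why: Kinetic deprotonation should occur at C8 (secondary) and not at the tertiary, alkoxy-bearing C6; the Mannich reaction, quaternisation and E1cB elimination then give the exocyclic enone while the ester and enol ether survive.

Step 16
Reactants: 22 α-methylene ketone
Product: 23 C12 aldehyde (C9–CH2–CHO)
Conditions: 1 M aq. HCl, THF, 0 °C to rt
Reagents that add atoms: water, O
Why: Mild hydrolysis of the methyl enol ether completes the one-carbon homologation; PMB ether, ester, enone and the C4 methylene should tolerate dilute acid.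

Step 17
Reactants: 24 tert-butyl (triphenyl-λ5-phosphanylidene)acetate; 25 acetyl chloride
Product: 26 tert-butyl buta-2,3-dienoate
Conditions: Et3N, CH2Cl2, 0 °C to rt
Reagents that add atoms: none
Why: Wittig olefination of ketene generated in situ is the standard route to 2,3-allenoates.

Step 18
Reactants: 26 tert-butyl buta-2,3-dienoate
Product: 27 tert-butyl 3-iodobut-3-enoate
Conditions: NaI, AcOH, rt
Reagents that add atoms: sodium iodide, [Na+].[I-]
Why: Hydroiodination of the 2,3-allenoate (iodide adds to the central carbon, protonation at C2) gives the β,γ-unsaturated β-iodo ester.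

Step 19
Reactants: 23 C12 aldehyde; 27 tert-butyl 3-iodobut-3-enoate
Product: 28 (12R)-allylic alcohol: C11H2–C12H(OH)–C13(=C16H2)–C14H2–CO2tBu on C9
Conditions: CrCl2 (4 equiv), NiCl2 (2 mol%), chiral oxazoline–sulfonamide ligand, Et3N, THF, rt
Reagents that add atoms: none
Why: Nozaki–Hiyama–Kishi addition of the alkenylchromium species is selective for the aldehyde over the hindered enone and the esters; the ligand sets C12 (12R) and the tert-butyl ester prevents lactonisation onto O12.

Step 20
Reactants: 28 (12R)-allylic alcohol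
Product: 29 (12R,13S)-epoxy alcohol (C13–C16 epoxide)
Conditions: Ti(OiPr)4 (20 mol%), D-(−)-diisopropyl tartrate (24 mol%), t-BuOOH, 4 Å MS, CH2Cl2, −20 °C
Reagents that add atoms: tert-butyl hydroperoxide, CC(C)(C)OO
Why: Sharpless epoxidation touches only the allylic-alcohol alkene; D-(−)-tartrate is matched with the 12R carbinol and gives the erythro epoxide (13S), while any 12S epimer is mismatched and is left behind.

Step 21
Reactants: 29 (12R,13S)-epoxy alcohol
Product: 30 (12R,13S)-12,13-dihydroxy 15,16-lactone (6-OPMB)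
Conditions: camphorsulfonic acid (0.2 equiv), CH2Cl2, 0 °C to rt
Reagents that add atoms: none
Why: Acid-promoted 5-exo opening of the epoxide at the primary carbon C16 by the ester carbonyl, with loss of isobutene, closes the γ-lactone and leaves the C13–O bond (13S) untouched.

Step 22
Reactants: 30 dihydroxy lactone
Product: 31 12-O-tiglate of 30
Conditions: (E)-2-methylbut-2-enoyl chloride, DMAP, pyridine, CH2Cl2, 0 °C to rt
Reagents that add atoms: (E)-2-methylbut-2-enoyl chloride, C/C=C(\C)C(Cl)=O
Why: Only the secondary C12 hydroxyl should be acylated; the tertiary C13 hydroxyl and the PMB ether are inert.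

Step 23
Reactants: 31 12-O-tiglate
Product: 32 CNP0182744.1 (target)
Conditions: DDQ, CH2Cl2/pH 7 buffer (10:1), 0 °C
Reagents that add atoms: none
Why: Oxidative PMB cleavage under neutral conditions frees the 6-hydroxyl last, so the α-ketol never meets base.

**Compound list**

1 | pentane-2,4-dione | CC(=O)CC(C)=O | starting material
2 | 3-diazopentane-2,4-dione | CC(=O)C(=[N+]=[N-])C(C)=O | intermediate
3 | (4-methoxyphenyl)methanol | COc1ccc(CO)cc1 | starting material
4 | 3-[(4-methoxybenzyl)oxy]pentane-2,4-dione | CC(=O)C(OCc1ccc(OC)cc1)C(C)=O | intermediate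
5 | (Z)-3-[(4-methoxybenzyl)oxy]-4-oxopent-2-en-2-yl trifluoromethanesulfonate | C/C(OS(=O)(=O)C(F)(F)F)=C(/OCc1ccc(OC)cc1)C(C)=O | intermediate
6 | (Z)-4-[(tert-butyldimethylsilyl)oxy]-3-[(4-methoxybenzyl)oxy]penta-2,4-dien-2-yl trifluoromethanesulfonate | C/C(OS(=O)(=O)C(F)(F)F)=C(/OCc1ccc(OC)cc1)C(O[Si](C)(C)C(C)(C)C)=C | intermediate
7 | 4-methylpent-3-en-2-one | CC(C)=CC(C)=O | starting material
8 | 2,3-dibromoprop-1-ene | BrCC(Br)=C | starting material
9 | 7-bromo-2-methylocta-2,7-dien-4-one | CC(C)=CC(=O)CCC(Br)=C | intermediate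
10 | (S)-7-bromo-2-methylocta-2,7-dien-4-ol | C=C(Br)CC[C@H](O)C=C(C)C | intermediate
11 | (S)-[(7-bromo-2-methylocta-2,7-dien-4-yl)oxy](tert-butyl)dimethylsilane | C=C(Br)CC[C@H](O[Si](C)(C)C(C)(C)C)C=C(C)C | intermediate
12 | (S,E)-7-bromo-4-[(tert-butyldimethylsilyl)oxy]-2-methylocta-2,7-dien-1-ol | C=C(Br)CC[C@H](O[Si](C)(C)C(C)(C)C)/C=C(\C)CO | intermediate
13 | (S,E)-7-bromo-4-[(tert-butyldimethylsilyl)oxy]-2-methylocta-2,7-dienal | C=C(Br)CC[C@H](O[Si](C)(C)C(C)(C)C)/C=C(\C)C=O | intermediate
14 | (S,E)-4-[(tert-butyldimethylsilyl)oxy]-2-methyl-7-(4,4,5,5-tetramethyl-1,3,2-dioxaborolan-2-yl)octa-2,7-dienal | C=C(B1OC(C)(C)C(C)(C)O1)CC[C@H](O[Si](C)(C)C(C)(C)C)/C=C(\C)C=O | intermediate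
15 | (2E,4S,8Z)-4,10-bis[(tert-butyldimethylsilyl)oxy]-9-[(4-methoxybenzyl)oxy]-2,8-dimethyl-7-methylideneundeca-2,8,10-trienal | C=C(CC[C@H](O[Si](C)(C)C(C)(C)C)/C=C(\C)C=O)/C(C)=C(\OCc1ccc(OC)cc1)C(O[Si](C)(C)C(C)(C)C)=C | intermediate
16 | Diels–Alder adduct: trans-decalin, 1-OTBS, 4-methylidene, C6(OPMB)=C7(OTBS), C9–CHO, ring stereocentres as in the target | C=C1CC[C@H](O[Si](C)(C)C(C)(C)C)[C@@H]2[C@]1(C)C(OCc3ccc(OC)cc3)=C(O[Si](C)(C)C(C)(C)C)C[C@@]2(C)C=O | intermediate
17 | as 16 with C9–CH=CH–OMe (E/Z mixture) | C=C1CC[C@H](O[Si](C)(C)C(C)(C)C)[C@@H]2[C@]1(C)C(OCc3ccc(OC)cc3)=C(O[Si](C)(C)C(C)(C)C)C[C@@]2(C)C=COC | intermediate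
18 | 1-hydroxy-7-ketone, (6S)-6-OPMB syn to CH3-19, C9–CH=CH–OMe | C=C1CC[C@H](O)[C@@H]2[C@]1(C)[C@H](OCc3ccc(OC)cc3)C(=O)C[C@@]2(C)C=COC | intermediate
19 | 1-O-isobutyrate of 18 | C=C1CC[C@H](OC(=O)C(C)C)[C@@H]2[C@]1(C)[C@H](OCc3ccc(OC)cc3)C(=O)C[C@@]2(C)C=COC | intermediate
20 | Mannich base: 19 with CH2NMe2 on C8 (C8 epimers) | C=C1CC[C@H](OC(=O)C(C)C)[C@@H]2[C@]1(C)[C@H](OCc3ccc(OC)cc3)C(=O)C(CN(C)C)[C@@]2(C)C=COC | intermediate
21 | trimethylammonium iodide of 20 | C=C1CC[C@H](OC(=O)C(C)C)[C@@H]2[C@]1(C)[C@H](OCc3ccc(OC)cc3)C(=O)C(C[N+](C)(C)C)[C@@]2(C)C=COC.[I-] | intermediate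
22 | α-methylene ketone (C8=C17H2), C9–CH=CH–OMe | C=C1CC[C@H](OC(=O)C(C)C)[C@@H]2[C@]1(C)[C@H](OCc3ccc(OC)cc3)C(=O)C(=C)[C@@]2(C)C=COC | intermediate
23 | C12 aldehyde (C9–CH2–CHO) | C=C1CC[C@H](OC(=O)C(C)C)[C@@H]2[C@]1(C)[C@H](OCc3ccc(OC)cc3)C(=O)C(=C)[C@@]2(C)CC=O | intermediate
24 | tert-butyl (triphenyl-λ5-phosphanylidene)acetate | CC(C)(C)OC(=O)C=P(c1ccccc1)(c1ccccc1)c1ccccc1 | starting material
25 | acetyl chloride | CC(Cl)=O | starting material
26 | tert-butyl buta-2,3-dienoate | C=C=CC(=O)OC(C)(C)C | intermediate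
27 | tert-butyl 3-iodobut-3-enoate | C=C(I)CC(=O)OC(C)(C)C | intermediate
28 | (12R)-allylic alcohol with tert-butyl ester side chain | C=C1CC[C@H](OC(=O)C(C)C)[C@@H]2[C@]1(C)[C@H](OCc3ccc(OC)cc3)C(=O)C(=C)[C@@]2(C)C[C@@H](O)C(=C)CC(=O)OC(C)(C)C | intermediate
29 | (12R,13S)-13,16-epoxy-12-ol tert-butyl ester | C=C1CC[C@H](OC(=O)C(C)C)[C@@H]2[C@]1(C)[C@H](OCc3ccc(OC)cc3)C(=O)C(=C)[C@@]2(C)C[C@@H](O)[C@]4(CC(=O)OC(C)(C)C)CO4 | intermediate
30 | (12R,13S)-12,13-dihydroxy-15,16-olide, 6-OPMB | C=C1CC[C@H](OC(=O)C(C)C)[C@@H]2[C@]1(C)[C@H](OCc3ccc(OC)cc3)C(=O)C(=C)[C@@]2(C)C[C@@H](O)[C@@]1(O)COC(=O)C1 | intermediate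
31 | 12-O-tiglate of 30 | C=C1CC[C@H](OC(=O)C(C)C)[C@@H]2[C@]1(C)[C@H](OCc3ccc(OC)cc3)C(=O)C(=C)[C@@]2(C)C[C@@H](OC(=O)/C(C)=C/C)[C@@]1(O)COC(=O)C1 | intermediate
32 | CNP0182744.1 | C=C1CC[C@H](OC(=O)C(C)C)[C@@H]2[C@]1(C)[C@H](O)C(=O)C(=C)[C@@]2(C)C[C@@H](OC(=O)/C(C)=C/C)[C@@]1(O)COC(=O)C1 | target

**Summary**

Total step count: 23.
Longest linear sequence: 17 steps (7 to 32: steps 5–16 and 19–23).

**Steps most likely to fail**

1. Step 11. The process at risk is poor endo/exo discrimination (cis-fused C5 epimer), and at 120 °C a competing [1,5]-hydrogen shift of the Z-methyl diene or hetero-Diels–Alder addition to the formyl group. The fallback replaces the thermal pericyclic closure by a Lewis-acid-induced, stepwise ionic annulation at low temperature on a diene made robust for it. It sets out from 5: KN(SiMe3)2 then iPr3SiOTf should give the triisopropylsilyl dienol ether triflate F1. Suzuki–Miyaura coupling with 14 gives the tetraene aldehyde F2. Me2AlCl (1.1 equiv, CH2Cl2, −78 °C) binds the formyl group and should trigger Mukaiyama–Michael attack of C5 on C10 followed by closure of C8–C9, with the formyl group held endo, to give the trans-fused adduct F3. Wittig methoxymethylenation gives the enol ether F4, and Bu4NF removes both silyl groups so that the route is rejoined at 18.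

2. Step 3. The process at risk is poor control of alkene geometry in the O-sulfonylation of the ambident diketonate; the wrong isomer would place the tether inside the diene and give the C5 epimer or a 2H-pyran after step 10. The fallback moves the geometry-defining step to a β-keto ester, where only one carbonyl can chelate and both enol triflate geometries are separately accessible by choice of cation, and builds the methyl ketone afterwards. It sets out from 3: Rh2(OAc)4-catalysed O–H insertion of methyl 2-diazo-3-oxobutanoate gives methyl 2-[(4-methoxybenzyl)oxy]-3-oxobutanoate F5. Triflation with aq. Me4NOH/Tf2O should give methyl (Z)-2-[(4-methoxybenzyl)oxy]-3-(triflyloxy)but-2-enoate F6 (OTf anti to the ester). iPrMgCl/MeNH(OMe)·HCl at −20 °C gives the Weinreb amide F7, and MeMgBr at −78 °C gives 5, where the route is rejoined.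

3. Step 19. The process at risk is poor reagent-controlled facial selectivity in the addition to the remote aldehyde, since the nearest stereocentre (C9) is too far away to help. The fallback sets C12 by ketone reduction instead of by the addition. It sets out from 23: coupling with 27 under CrCl2/NiCl2 without ligand gives 28 together with its 12S epimer F8. DMP (1,1,1-triacetoxy-1,1-dihydro-1,2-benziodoxol-3(1H)-one) oxidises the mixture to the C12 enone F9. Corey–Bakshi–Shibata reduction with (S)-2-methyl-CBS-oxazaborolidine and catecholborane (alkenyl as the large group; the C7 ketone is shielded by C6 and C9) should return 28 as the 12R carbinol.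

**Further compounds**

F1 | step 11 | (Z)-3-[(4-methoxybenzyl)oxy]-4-[(triisopropylsilyl)oxy]penta-2,4-dien-2-yl trifluoromethanesulfonate | C/C(OS(=O)(=O)C(F)(F)F)=C(/OCc1ccc(OC)cc1)C(O[Si](C(C)C)(C(C)C)C(C)C)=C
F2 | step 11 | triisopropylsilyl analogue of 15 | C=C(CC[C@H](O[Si](C)(C)C(C)(C)C)/C=C(\C)C=O)/C(C)=C(\OCc1ccc(OC)cc1)C(O[Si](C(C)C)(C(C)C)C(C)C)=C
F3 | step 11 | triisopropylsilyl analogue of 16 | C=C1CC[C@H](O[Si](C)(C)C(C)(C)C)[C@@H]2[C@]1(C)C(OCc3ccc(OC)cc3)=C(O[Si](C(C)C)(C(C)C)C(C)C)C[C@@]2(C)C=O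
F4 | step 11 | triisopropylsilyl analogue of 17 | C=C1CC[C@H](O[Si](C)(C)C(C)(C)C)[C@@H]2[C@]1(C)C(OCc3ccc(OC)cc3)=C(O[Si](C(C)C)(C(C)C)C(C)C)C[C@@]2(C)C=COC
F5 | step 3 | methyl 2-[(4-methoxybenzyl)oxy]-3-oxobutanoate | COC(=O)C(OCc1ccc(OC)cc1)C(C)=O
F6 | step 3 | methyl (Z)-2-[(4-methoxybenzyl)oxy]-3-{[(trifluoromethyl)sulfonyl]oxy}but-2-enoate | C/C(OS(=O)(=O)C(F)(F)F)=C(/OCc1ccc(OC)cc1)C(=O)OC
F7 | step 3 | (Z)-4-[methoxy(methyl)amino]-3-[(4-methoxybenzyl)oxy]-4-oxobut-2-en-2-yl trifluoromethanesulfonate | C/C(OS(=O)(=O)C(F)(F)F)=C(/OCc1ccc(OC)cc1)C(=O)N(C)OC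
F8 | step 19 | 12S epimer of 28 | C=C1CC[C@H](OC(=O)C(C)C)[C@@H]2[C@]1(C)[C@H](OCc3ccc(OC)cc3)C(=O)C(=C)[C@@]2(C)C[C@H](O)C(=C)CC(=O)OC(C)(C)C
F9 | step 19 | C12 ketone (enone) derived from 28 and F8 | C=C1CC[C@H](OC(=O)C(C)C)[C@@H]2[C@]1(C)[C@H](OCc3ccc(OC)cc3)C(=O)C(=C)[C@@]2(C)CC(=O)C(=C)CC(=O)OC(C)(C)C
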